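**Plan**
- Feature: ring A bears oxygen on each of C5, C6, C7 and C8. These four adjacent carbons map onto the four ring carbons of a squaric ester, and the C4a–C8a bond they are fused to is a C=C bond of the 4-pyranone ring C.
- Cuts, late to early: the three ring B O–benzyl bonds, O7–tert-butyl and O8–methyl; then C8–C8a (electrocyclic closure of ring A) and C4a–C5 (Grignard addition to tert-butyl methyl squarate).
- Ring C is cut at O1–C8a and C3–C4 (cyclodehydration after C-acylation), and the C2–C1' bond goes back to an aryllithium and a Weinreb amide.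
- Forward: ring B is bought as the aryl bromide, ring C is built and iodinated at the future C4a, the squarate is attached, and ring A closes last by thermal ring expansion; 8-O-methylation and two deprotections finish.
- Stereochemistry: the target has no stereocentre; the carbinol carbon of the cyclobutenone adduct is racemic and becomes aromatic C5.

Key step: step 9

Remark: ring C is assembled by acylation and cyclodehydration of an α-methoxy aryl ketone, because this places the C3 methoxy group and the free C–H pair of the pyranone without any oxidation step.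

Step 1
Reactants: 1 5-bromo-1,2,3-trimethoxybenzene
Product: 2 5-bromobenzene-1,2,3-triol
Conditions: BBr3 (3.5 equiv), CH2Cl2, −78 °C to rt; then H2O, 0 °C
Reagents that add atoms: none
Why: Lewis-acid ether cleavage (BBr3 demethylation) should remove all three aryl methyl ethers and leave the aryl bromide intact, so that the ring B oxygens can be re-protected as hydrogenolysable benzyl ethers.

Step 2
Reactants: 2 5-bromobenzene-1,2,3-triol
Product: 3 5-bromo-1,2,3-tris(benzyloxy)benzene
Conditions: BnBr (3.6 equiv), K2CO3 (5 equiv), DMF, 60 °C, under N2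
Reagents that add atoms: benzyl bromide, BrCc1ccccc1
Why: Williamson ether synthesis on the three phenoxides, run under nitrogen because the pyrogallol is oxidised by air in base.

Step 3
Reactants: 3 5-bromo-1,2,3-tris(benzyloxy)benzene; 4 N,2-dimethoxy-N-methylacetamide
Product: 6 2-methoxy-1-[3,4,5-tris(benzyloxy)phenyl]ethan-1-one, via aryllithium 5 (not isolated)
Conditions: n-BuLi (1.05 equiv), THF, −78 °C; then 4, −78 to 0 °C; aq. NH4Cl
Reagents that add atoms: none
Why: Bromine–lithium exchange followed by Weinreb ketone synthesis, in which the chelated tetrahedral adduct prevents over-addition, should give the aryl ketone whose only enolisable carbon already carries the future C3 methoxy group.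

Step 4
Reactants: 6 2-methoxy-1-[3,4,5-tris(benzyloxy)phenyl]ethan-1-one; 7 (E)-3-ethoxyacryloyl chloride
Product: 9 3-methoxy-2-[3,4,5-tris(benzyloxy)phenyl]-4H-pyran-4-one, via enol ether diketone 8 (not isolated)
Conditions: MgBr2·OEt2 (2.5 equiv), i-Pr2NEt (3 equiv), CH2Cl2, 0 °C to rt; 1 M HCl wash; then TFA (5 equiv), CH2Cl2, rt
Reagents that add atoms: none
Why: Soft-enolisation C-acylation of the magnesium-chelated α-methoxy ketone should give the 1,3-diketone, whose enol oxygen then adds to the β-ethoxy enone and expels ethanol under acid (acid-catalysed cyclodehydration to a 4-pyranone).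

Step 5
Reactants: 9 3-methoxy-2-[3,4,5-tris(benzyloxy)phenyl]-4H-pyran-4-one
Product: 10 5-iodo-3-methoxy-2-[3,4,5-tris(benzyloxy)phenyl]-4H-pyran-4-one
Conditions: I2 (2 equiv), pyridine–CH2Cl2 (1:1), rt to 40 °C, dark; aq. Na2S2O3
Reagents that add atoms: iodine, II
Why: Pyridine-mediated α-iodination of a β-oxygenated enone (conjugate addition of pyridine at C6, iodination at C5, elimination) should iodinate the only enone α-CH, while molecular iodine is too weak an electrophile to substitute the alkoxy-rich ring B.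

Step 6
Reactants: 11 dimethyl squarate (3,4-dimethoxycyclobut-3-ene-1,2-dione)
Product: 12 3-hydroxy-4-methoxycyclobut-3-ene-1,2-dione
Conditions: NaOH (1.0 equiv), THF–H2O, 0 °C to rt; then HCl (1.0 equiv), evaporation, extraction into acetone
Reagents that add atoms: sodium hydroxide, [Na+].[OH-]
Why: Saponification of the vinylogous ester (addition–elimination at an alkoxy-bearing carbon) should stop after one methoxy group, because the squarate monoanion formed is deactivated toward a second attack.

Step 7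
Reactants: 12 3-hydroxy-4-methoxycyclobut-3-ene-1,2-dione
Product: 13 3-tert-butoxy-4-methoxycyclobut-3-ene-1,2-dione
Conditions: tert-butyl 2,2,2-trichloroacetimidate (2 equiv), THF–cyclohexane, rt
Reagents that add atoms: tert-butyl 2,2,2-trichloroacetimidate, CC(C)(C)OC(=N)C(Cl)(Cl)Cl
Why: Acid-promoted tert-butylation with a trichloroacetimidate, triggered here by the strongly acidic vinylogous acid itself, should give the mixed squarate without base or mineral acid.

Step 8
Reactants: 10 5-iodo-3-methoxy-2-[3,4,5-tris(benzyloxy)phenyl]-4H-pyran-4-one; 13 3-tert-butoxy-4-methoxycyclobut-3-ene-1,2-dione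
Product: 15 racemic 2-tert-butoxy-4-hydroxy-3-methoxy-4-{5-methoxy-4-oxo-6-[3,4,5-tris(benzyloxy)phenyl]-4H-pyran-3-yl}cyclobut-2-en-1-one, via pyranonylmagnesium chloride 14 (not isolated)
Conditions: i-PrMgCl·LiCl (1.05 equiv), THF, −78 °C, 20 min; then 13 (1.2 equiv), THF, −78 °C; aq. NH4Cl at −78 °C
Reagents that add atoms: none
Why: Iodine–magnesium exchange on the α-iodo-β-alkoxy enone should give an alkenyl Grignard reagent that is kept at −78 °C to hold back β-elimination and adds 1,2 to the squarate carbonyl next to the methoxy-bearing carbon, because the tert-butoxy group screens the other carbonyl and the methoxy oxygen can chelate magnesium; the carbinol carbon forms as a racemate, which does not matter since it becomes aromatic C5.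

Step 9
Reactants: 15 racemic 2-tert-butoxy-4-hydroxy-3-methoxy-4-{5-methoxy-4-oxo-6-[3,4,5-tris(benzyloxy)phenyl]-4H-pyran-3-yl}cyclobut-2-en-1-one
Product: 18 7-tert-butoxy-5,8-dihydroxy-3,6-dimethoxy-2-[3,4,5-tris(benzyloxy)phenyl]-4H-chromen-4-one, via dienylketene 16 (not isolated), via dienone 17 (not isolated)
Conditions: degassed toluene (0.02 M), 110 °C, argon (p-xylene, 138 °C, if conversion is slow)
Reagents that add atoms: none
Why: Heating opens the cyclobutenone by a conrotatory four-electron electrocyclic ring opening in which the C4 hydroxyl, as a donor, rotates outward, so that the pyranonyl group of dienylketene 16 points inward toward the ketene. The ketene carbon then joins the pyranone CH carbon next to the ring oxygen in a thermal disrotatory six-electron electrocyclisation that forms the C8–C8a bond and closes ring A as the six-membered dienone 17, and a proton shift from C8a to the new C8 oxygen aromatises it to hydroquinone 18. The closest known reaction type is the thermal ring expansion of 4-aryl-, 4-heteroaryl- and 4-alkenyl-4-hydroxycyclobutenones from squaric esters to hydroquinones (Moore rearrangement). No stereocentre has to be controlled, since the carbinol centre of 15 and the transient C8a centre of 17 both end as sp2 carbons. The step needs outward rotation of the hydroxyl, which the torquoselectivity of a free 4-hydroxyl should secure and which keeps the hydroxyl from trapping the ketene as a butenolide, and it needs closure at one site, which is secured because C6 of the pyranone is the only neighbour of the attachment carbon that carries hydrogen. The cyclobutenone carbons map as carbinol carbon to C5, methoxy carbon to C6, tert-butoxy carbon to C7 and carbonyl carbon to C8, so the 5-hydroxyl is chelated to the C4 carbonyl and the 8-hydroxyl is free.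

Step 10
Reactants: 18 7-tert-butoxy-5,8-dihydroxy-3,6-dimethoxy-2-[3,4,5-tris(benzyloxy)phenyl]-4H-chromen-4-one
Product: 19 7-tert-butoxy-5-hydroxy-3,6,8-trimethoxy-2-[3,4,5-tris(benzyloxy)phenyl]-4H-chromen-4-one
Conditions: MeI (1.2 equiv), K2CO3 (1.5 equiv), degassed acetone, rt, argon
Reagents that add atoms: iodomethane, CI
Why: Williamson methylation should occur at the free 8-hydroxyl, because the 5-hydroxyl is held in a hydrogen bond to the C4 carbonyl and is the least acidic and least nucleophilic phenol of a flavone; exclusion of air protects the hydroquinone monoanion.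

Step 11
Reactants: 19 7-tert-butoxy-5-hydroxy-3,6,8-trimethoxy-2-[3,4,5-tris(benzyloxy)phenyl]-4H-chromen-4-one
Product: 20 5,7-dihydroxy-3,6,8-trimethoxy-2-[3,4,5-tris(benzyloxy)phenyl]-4H-chromen-4-one
Conditions: TFA–CH2Cl2 (1:4), 0 °C to rt
Reagents that add atoms: none
Why: Acidolysis of the aryl tert-butyl ether (loss of the tert-butyl cation as 2-methylpropene) should be far faster than cleavage of aryl benzyl or methyl ethers under these conditions.

Step 12
Reactants: 20 5,7-dihydroxy-3,6,8-trimethoxy-2-[3,4,5-tris(benzyloxy)phenyl]-4H-chromen-4-one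
Product: 21 5,7-dihydroxy-3,6,8-trimethoxy-2-(3,4,5-trihydroxyphenyl)-4H-chromen-4-one (5,7,3',4',5'-pentahydroxy-3,6,8-trimethoxyflavone)
Conditions: H2 (1 atm), 10% Pd/C, THF–MeOH, rt
Reagents that add atoms: none
Why: Catalytic hydrogenolysis should cleave the three benzyl ethers and spare the methyl ethers and the tetrasubstituted C2=C3 bond of the flavone.

**Compound list**
1 | 5-bromo-1,2,3-trimethoxybenzene | COc1cc(Br)cc(OC)c1OC | starting material
2 | 5-bromobenzene-1,2,3-triol | Oc1cc(Br)cc(O)c1O | intermediate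
3 | 5-bromo-1,2,3-tris(benzyloxy)benzene | Brc1cc(OCc2ccccc2)c(OCc2ccccc2)c(OCc2ccccc2)c1 | intermediate
4 | N,2-dimethoxy-N-methylacetamide | COCC(=O)N(C)OC | starting material
5 | [3,4,5-tris(benzyloxy)phenyl]lithium | [Li]c1cc(OCc2ccccc2)c(OCc2ccccc2)c(OCc2ccccc2)c1 | intermediate
6 | 2-methoxy-1-[3,4,5-tris(benzyloxy)phenyl]ethan-1-one | COCC(=O)c1cc(OCc2ccccc2)c(OCc2ccccc2)c(OCc2ccccc2)c1 | intermediate
7 | (E)-3-ethoxyacryloyl chloride | CCO/C=C/C(=O)Cl | starting material
8 | (E)-5-ethoxy-2-methoxy-1-[3,4,5-tris(benzyloxy)phenyl]pent-4-ene-1,3-dione (racemic, largely enolised) | CCO/C=C/C(=O)C(OC)C(=O)c1cc(OCc2ccccc2)c(OCc2ccccc2)c(OCc2ccccc2)c1 | intermediate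
9 | 3-methoxy-2-[3,4,5-tris(benzyloxy)phenyl]-4H-pyran-4-one | COc1c(-c2cc(OCc3ccccc3)c(OCc3ccccc3)c(OCc3ccccc3)c2)occc1=O | intermediate
10 | 5-iodo-3-methoxy-2-[3,4,5-tris(benzyloxy)phenyl]-4H-pyran-4-one | COc1c(-c2cc(OCc3ccccc3)c(OCc3ccccc3)c(OCc3ccccc3)c2)occ(I)c1=O | intermediate
11 | dimethyl squarate (3,4-dimethoxycyclobut-3-ene-1,2-dione) | COC1=C(OC)C(=O)C1=O | starting material
12 | 3-hydroxy-4-methoxycyclobut-3-ene-1,2-dione | COC1=C(O)C(=O)C1=O | intermediate
13 | 3-tert-butoxy-4-methoxycyclobut-3-ene-1,2-dione | COC1=C(OC(C)(C)C)C(=O)C1=O | intermediate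
14 | chloro{5-methoxy-4-oxo-6-[3,4,5-tris(benzyloxy)phenyl]-4H-pyran-3-yl}magnesium (LiCl complex) | COc1c(-c2cc(OCc3ccccc3)c(OCc3ccccc3)c(OCc3ccccc3)c2)occ([Mg]Cl)c1=O | intermediate
15 | racemic 2-tert-butoxy-4-hydroxy-3-methoxy-4-{5-methoxy-4-oxo-6-[3,4,5-tris(benzyloxy)phenyl]-4H-pyran-3-yl}cyclobut-2-en-1-one | COc1c(-c2cc(OCc3ccccc3)c(OCc3ccccc3)c(OCc3ccccc3)c2)occ(C2(O)C(OC)=C(OC(C)(C)C)C2=O)c1=O | intermediate
16 | (3Z)-2-tert-butoxy-4-hydroxy-3-methoxy-4-{5-methoxy-4-oxo-6-[3,4,5-tris(benzyloxy)phenyl]-4H-pyran-3-yl}buta-1,3-dien-1-one (dienylketene, hydroxyl outward, pyranonyl cis to the ketene-bearing carbon) | O=C=C(OC(C)(C)C)/C(OC)=C(/O)c1coc(-c2cc(OCc3ccccc3)c(OCc3ccccc3)c(OCc3ccccc3)c2)c(OC)c1=O | intermediate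
17 | racemic 7-tert-butoxy-5-hydroxy-3,6-dimethoxy-2-[3,4,5-tris(benzyloxy)phenyl]-4H-chromene-4,8(8aH)-dione | COC1=C(c2cc(OCc3ccccc3)c(OCc3ccccc3)c(OCc3ccccc3)c2)OC2C(=O)C(OC(C)(C)C)=C(OC)C(O)=C2C1=O | intermediate
18 | 7-tert-butoxy-5,8-dihydroxy-3,6-dimethoxy-2-[3,4,5-tris(benzyloxy)phenyl]-4H-chromen-4-one | COc1c(-c2cc(OCc3ccccc3)c(OCc3ccccc3)c(OCc3ccccc3)c2)oc2c(O)c(OC(C)(C)C)c(OC)c(O)c2c1=O | intermediate
19 | 7-tert-butoxy-5-hydroxy-3,6,8-trimethoxy-2-[3,4,5-tris(benzyloxy)phenyl]-4H-chromen-4-one | COc1c(-c2cc(OCc3ccccc3)c(OCc3ccccc3)c(OCc3ccccc3)c2)oc2c(OC)c(OC(C)(C)C)c(OC)c(O)c2c1=O | intermediate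
20 | 5,7-dihydroxy-3,6,8-trimethoxy-2-[3,4,5-tris(benzyloxy)phenyl]-4H-chromen-4-one | COc1c(-c2cc(OCc3ccccc3)c(OCc3ccccc3)c(OCc3ccccc3)c2)oc2c(OC)c(O)c(OC)c(O)c2c1=O | intermediate
21 | 5,7-dihydroxy-3,6,8-trimethoxy-2-(3,4,5-trihydroxyphenyl)-4H-chromen-4-one | COc1c(O)c(OC)c2oc(-c3cc(O)c(O)c(O)c3)c(OC)c(=O)c2c1O | target

**Step count**
Total steps: 12. Longest linear sequence: 10 (steps 1–5 and 8–12); steps 6–7 make the squarate partner.

**Steps most likely to fail**

1. Step 8: poor site selectivity between the two squarate carbonyls; attack next to the tert-butoxy carbon would put the methoxy group on C7. (β-Elimination of the magnesium reagent is a lesser concern, held back by the low temperature.)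
   Fallback, setting out from iodide 10 and coming back at target 21: Grignard reagent 14 is made as in step 8 and added to the symmetrical 3,4-di-tert-butoxycyclobut-3-ene-1,2-dione F1, whose two carbonyls are equivalent. This should give the racemic 2,3-di-tert-butoxy-4-hydroxy-4-pyranonylcyclobutenone F2. Thermolysis in toluene as in step 9 should give 6,7-di-tert-butoxy-5,8-dihydroxy-3-methoxy-2-[3,4,5-tris(benzyloxy)phenyl]-4H-chromen-4-one F3. MeI/K2CO3 under argon should methylate the unchelated 8-hydroxyl to the 8-methyl ether F4. TFA in CH2Cl2 should remove both tert-butyl groups to give the 5,6,7-triol F5. BnBr (1 equiv)/K2CO3 in acetone should benzylate the most acidic 7-hydroxyl, para to the carbonyl, to give the 7-benzyl ether F6. MeI/K2CO3 should then methylate the 6-hydroxyl while the chelated 5-hydroxyl stays free, giving the 6-methyl ether F7. Hydrogenolysis as in step 12 of all four benzyl ethers gives 21.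

2. Step 9: if closure onto the weakly aromatic pyranone is slow, the tertiary hydroxyl may capture the ketene as a butenolide; the hydroquinone may also be oxidised by air to the 5,8-quinone.
   Fallback, setting out from 15 and coming back at 19: the carbinol is silylated (TESOTf, 2,6-lutidine, CH2Cl2, −78 °C) to the 4-(triethylsilyloxy)cyclobutenone F8, which has no free hydroxyl to trap the ketene. Thermolysis in toluene should give the mono-protected hydroquinone 7-tert-butoxy-8-hydroxy-3,6-dimethoxy-5-(triethylsilyloxy)chromone F9, which is not prone to quinone formation. MeI/K2CO3 in acetone should methylate the only free hydroxyl to the 8-methyl ether F10. Bu4NF/AcOH in THF at 0 °C removes the silyl group and gives 19.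

3. Step 5: the pyranone may be too weakly nucleophilic for iodine–pyridine, and stronger iodinating agents would begin to substitute ring B (loss of chemoselectivity).
   Fallback, setting out from 9 and coming back at 10: pyrrolidine in EtOH at rt should open the pyranone at the unsubstituted C6 to the enaminone (E)-2-methoxy-5-(pyrrolidin-1-yl)-1-[3,4,5-tris(benzyloxy)phenyl]pent-4-ene-1,3-dione F11. Iodine in CHCl3 should iodinate the enaminone α-carbon, and the enol oxygen recloses the ring with loss of pyrrolidine (iodinative cyclisation of an enaminone, the standard route to 3-iodochromones), giving 10.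

**Further compounds**
F1 | step 8 | 3,4-di-tert-butoxycyclobut-3-ene-1,2-dione | CC(C)(C)OC1=C(OC(C)(C)C)C(=O)C1=O
F2 | step 8 | racemic 2,3-di-tert-butoxy-4-hydroxy-4-{5-methoxy-4-oxo-6-[3,4,5-tris(benzyloxy)phenyl]-4H-pyran-3-yl}cyclobut-2-en-1-one | COc1c(-c2cc(OCc3ccccc3)c(OCc3ccccc3)c(OCc3ccccc3)c2)occ(C2(O)C(OC(C)(C)C)=C(OC(C)(C)C)C2=O)c1=O
F3 | step 8 | 6,7-di-tert-butoxy-5,8-dihydroxy-3-methoxy-2-[3,4,5-tris(benzyloxy)phenyl]-4H-chromen-4-one | COc1c(-c2cc(OCc3ccccc3)c(OCc3ccccc3)c(OCc3ccccc3)c2)oc2c(O)c(OC(C)(C)C)c(OC(C)(C)C)c(O)c2c1=O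
F4 | step 8 | 6,7-di-tert-butoxy-5-hydroxy-3,8-dimethoxy-2-[3,4,5-tris(benzyloxy)phenyl]-4H-chromen-4-one | COc1c(-c2cc(OCc3ccccc3)c(OCc3ccccc3)c(OCc3ccccc3)c2)oc2c(OC)c(OC(C)(C)C)c(OC(C)(C)C)c(O)c2c1=O
F5 | step 8 | 5,6,7-trihydroxy-3,8-dimethoxy-2-[3,4,5-tris(benzyloxy)phenyl]-4H-chromen-4-one | COc1c(-c2cc(OCc3ccccc3)c(OCc3ccccc3)c(OCc3ccccc3)c2)oc2c(OC)c(O)c(O)c(O)c2c1=O
F6 | step 8 | 7-(benzyloxy)-5,6-dihydroxy-3,8-dimethoxy-2-[3,4,5-tris(benzyloxy)phenyl]-4H-chromen-4-one | COc1c(-c2cc(OCc3ccccc3)c(OCc3ccccc3)c(OCc3ccccc3)c2)oc2c(OC)c(OCc3ccccc3)c(O)c(O)c2c1=O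
F7 | step 8 | 7-(benzyloxy)-5-hydroxy-3,6,8-trimethoxy-2-[3,4,5-tris(benzyloxy)phenyl]-4H-chromen-4-one | COc1c(-c2cc(OCc3ccccc3)c(OCc3ccccc3)c(OCc3ccccc3)c2)oc2c(OC)c(OCc3ccccc3)c(OC)c(O)c2c1=O
F8 | step 9 | racemic 2-tert-butoxy-3-methoxy-4-{5-methoxy-4-oxo-6-[3,4,5-tris(benzyloxy)phenyl]-4H-pyran-3-yl}-4-[(triethylsilyl)oxy]cyclobut-2-en-1-one | COc1c(-c2cc(OCc3ccccc3)c(OCc3ccccc3)c(OCc3ccccc3)c2)occ(C2(O[Si](CC)(CC)CC)C(OC)=C(OC(C)(C)C)C2=O)c1=O
F9 | step 9 | 7-tert-butoxy-8-hydroxy-3,6-dimethoxy-5-[(triethylsilyl)oxy]-2-[3,4,5-tris(benzyloxy)phenyl]-4H-chromen-4-one | COc1c(-c2cc(OCc3ccccc3)c(OCc3ccccc3)c(OCc3ccccc3)c2)oc2c(O)c(OC(C)(C)C)c(OC)c(O[Si](CC)(CC)CC)c2c1=O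
F10 | step 9 | 7-tert-butoxy-3,6,8-trimethoxy-5-[(triethylsilyl)oxy]-2-[3,4,5-tris(benzyloxy)phenyl]-4H-chromen-4-one | COc1c(-c2cc(OCc3ccccc3)c(OCc3ccccc3)c(OCc3ccccc3)c2)oc2c(OC)c(OC(C)(C)C)c(OC)c(O[Si](CC)(CC)CC)c2c1=O
F11 | step 5 | (E)-2-methoxy-5-(pyrrolidin-1-yl)-1-[3,4,5-tris(benzyloxy)phenyl]pent-4-ene-1,3-dione | COC(C(=O)/C=C/N1CCCC1)C(=O)c1cc(OCc2ccccc2)c(OCc2ccccc2)c(OCc2ccccc2)c1
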